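The route reads the C3 carbinol of the dihydropyran ring, which sits between quaternary C2 and benzylic C4, as the remnant of a C3=C4 cis-alkene in a 2,2-dimethyl-2H-chromene. One catalytic, enantioselective oxygen transfer to that alkene forms the C3–O and C4–O bonds, closes the oxirane and fixes C3 as R. The surplus benzylic C4–O bond is then cut reductively. The substrate is 6-acetyl-2,2-dimethyl-2H-chromene-5,7-diyl diacetate. Its ester groups are installed before the pyran ring is formed, so only the oxygen para to the acetyl group can close the ring. The 4-hydroxy-2-pyranone half is joined last at C8 through a one-carbon bridge.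

Key step: step 4

Remark: the sense of induction is assumed from other 2,2-dimethylchromenes, with which the (R,R)-catalyst gives (3R,4R)-oxiranes; commercial trihydroxyacetophenone monohydrate is assumed to be dried azeotropically with toluene before use.

Step 1
Reactants: 1 2,4,6-trihydroxyacetophenone; 2 3-chloro-3-methylbut-1-yne
Product: 3 1-[2,6-dihydroxy-4-(2-methylbut-3-yn-2-yloxy)phenyl]ethanone
Conditions: CuCl2·2H2O (1 mol%), DBU (1.1 equiv), 2 (1.1 equiv), MeCN, 0 °C, N2
Reagents that add atoms: none
Why: Copper-catalysed propargylic etherification: the chloride ionises by way of a copper acetylide to an allenylidene-type electrophile, which is captured at its tertiary carbon by the phenoxide of O4–H, the most acidic hydroxyl and the only one not hydrogen-bonded to the acetyl carbonyl, so one equivalent of base should confine the reaction to the para oxygen.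

Step 2
Reactants: 3 1-[2,6-dihydroxy-4-(2-methylbut-3-yn-2-yloxy)phenyl]ethanone
Product: 4 2-acetyl-5-(2-methylbut-3-yn-2-yloxy)benzene-1,3-diyl diacetate
Conditions: Ac2O (3 equiv), pyridine, DMAP (5 mol%), CH2Cl2, 0 °C to rt
Reagents that add atoms: acetic anhydride, CC(=O)OC(C)=O
Why: DMAP-catalysed O-acylation caps both ortho hydroxyls, which blocks ring closure through an ortho oxygen in the next step (the path to the 8-acetyl isomer) and already provides the electron-poor arene that the oxirane will need.

Step 3
Reactants: 4 2-acetyl-5-(2-methylbut-3-yn-2-yloxy)benzene-1,3-diyl diacetate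
Product: 7 6-acetyl-2,2-dimethyl-2H-chromene-5,7-diyl diacetate, via allenylphenol 5 (not isolated), via vinyl quinone methide 6 (not isolated)
Conditions: 1,2-dichlorobenzene, 160 °C, N2
Reagents that add atoms: none
Why: Aryl propargyl ether Claisen cascade: a [3,3] shift to one of the two equivalent ortho carbons, enolisation to 5, a 1,5-hydrogen shift to 6 and an oxa-6π electrocyclisation follow one another, and since the oxygen para to the acetyl group is the only free one, the 6-acetyl chromene is the only regioisomer that can form.

Step 4
Reactants: 7 6-acetyl-2,2-dimethyl-2H-chromene-5,7-diyl diacetate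
Product: 8 (3R,4R)-6-acetyl-3,4-epoxy-2,2-dimethylchroman-5,7-diyl diacetate
Conditions: (R,R)-[N,N'-bis(3,5-di-tert-butylsalicylidene)cyclohexane-1,2-diaminato]manganese chloride, C36H52ClMnN2O2 (5 mol%), mCPBA (2 equiv), NMO (5 equiv), CH2Cl2, −78 °C; cold aq. NaHCO3/Na2S2O3 wash
Reagents that add atoms: mCPBA, O=C(OO)c1cccc(Cl)c1
Why: mCPBA, moderated as its NMO adduct, oxidises the trivalent manganese salen chloride to a pentavalent oxomanganese species, which meets the C3=C4 alkene side-on and passes its oxygen first to C3 and then, by collapse of the benzylic C4 radical, to C4. This is the Jacobsen–Katsuki epoxidation, for which 2,2-dimethylchromenes are a classic substrate class. The oxirane closes in a 3-exo manner onto the manganese-bound oxygen and can only be cis-fused to the six-membered pyran ring, so the relative configuration of C3 and C4 is dictated by that ring. The absolute configuration of both centres comes from the catalyst, since the (R,R)-diamine backbone and the tert-butyl groups leave one approach path in which the arene points away from the bulky groups and quaternary C2 disfavours the reverse orientation, which should give the (3R,4R)-oxirane. Only enantioface selection is needed, because 7 holds a single alkene, and the rigid, conjugated cis-alkene next to C2 secures it. The two acetates and the acetyl group reduce electron donation from O5 and O7, so the benzylic C4–O bond should survive at −78 °C, and the water-free medium spares the aryl esters.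

Step 5
Reactants: 8 (3R,4R)-6-acetyl-3,4-epoxy-2,2-dimethylchroman-5,7-diyl diacetate
Product: 9 (3R)-6-acetyl-3-hydroxy-2,2-dimethylchroman-5,7-diyl diacetate
Conditions: H2 (1 atm), 10% Pd/C, EtOAc, rt
Reagents that add atoms: none
Why: Heterogeneous hydrogenolysis of a benzylic C–O bond: only C4–O is benzylic, so palladium cleaves it and leaves C3–O and its R configuration untouched, while the non-nucleophilic solvent prevents solvolysis and the doubly ortho-flanked aryl ketone should be reduced far more slowly.

Step 6
Reactants: 9 (3R)-6-acetyl-3-hydroxy-2,2-dimethylchroman-5,7-diyl diacetate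
Product: 10 1-[(3R)-3,5,7-trihydroxy-2,2-dimethylchroman-6-yl]ethanone
Conditions: K2CO3 (2.2 equiv), degassed MeOH, 0 °C to rt; then 1 M HCl
Reagents that add atoms: none
Why: Base-mediated transesterification (methanolysis) of the two activated aryl acetates should be much faster than any enolate acyl transfer of the Baker–Venkataraman type, and no bond to C3 is involved.

Step 7
Reactants: 10 1-[(3R)-3,5,7-trihydroxy-2,2-dimethylchroman-6-yl]ethanone
Product: 11 1-{(3R)-8-[(dimethylamino)methyl]-3,5,7-trihydroxy-2,2-dimethylchroman-6-yl}ethanone hydroiodide
Conditions: Me2N=CH2+ I− (1.0 equiv), MeCN, 0 °C to rt; evaporate, triturate with Et2O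
Reagents that add atoms: N,N-dimethylmethyleneiminium iodide (Eschenmoser's salt), C=[N+](C)C.[I-]
Why: Mannich aminomethylation by a preformed iminium ion: C8 is the only unsubstituted ring carbon and is activated by O1 and O7 (ortho) and O5 (para), and the absence of free formaldehyde and the low temperature should prevent symmetrical methylene bridging.

Step 8
Reactants: 12 methyl 3-oxopentanoate; 13 N-methoxy-N-methylpropanamide
Product: 15 methyl 4-methyl-3,5-dioxoheptanoate, via sodium lithium dienolate 14 (not isolated)
Conditions: NaH (1.1 equiv), THF, 0 °C; n-BuLi (1.05 equiv), 0 °C; 13, −78 to 0 °C; then 1 M HCl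
Reagents that add atoms: none
Why: γ-Acylation of a β-keto ester dianion combined with the Weinreb ketone synthesis: the more basic C4 terminus of 14 attacks the amide, and the chelated tetrahedral adduct lasts until the quench, which prevents both over-addition and proton transfer from the more acidic product.

Step 9
Reactants: 15 methyl 4-methyl-3,5-dioxoheptanoate
Product: 16 6-ethyl-4-hydroxy-5-methyl-2H-pyran-2-one
Conditions: DBU (0.3 equiv), toluene, 110 °C; then 1 M HCl wash
Reagents that add atoms: none
Why: Base-catalysed lactonisation of a 3,5-dioxo ester: the C5 enolate oxygen attacks the ester carbonyl in a 6-exo-trig acyl substitution, and loss of methanol gives the conjugated 4-hydroxy-2-pyranone as the thermodynamic sink.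

Step 10
Reactants: 11 1-{(3R)-8-[(dimethylamino)methyl]-3,5,7-trihydroxy-2,2-dimethylchroman-6-yl}ethanone hydroiodide; 16 6-ethyl-4-hydroxy-5-methyl-2H-pyran-2-one
Product: 18 3-{[(3R)-6-acetyl-3,5,7-trihydroxy-2,2-dimethylchroman-8-yl]methyl}-6-ethyl-4-hydroxy-5-methyl-2H-pyran-2-one (target), via ortho-quinone methide 17 (not isolated)
Conditions: 16 (1.2 equiv), NaOAc (1.2 equiv), EtOH, 70 °C, argon; then 0.5 M HCl
Reagents that add atoms: none
Why: Michael addition to an ortho-quinone methide: the acetate buffer allows loss of dimethylamine across O7–H and the C8 methylene to give 17, and C3 of pyranone 16, its only nucleophilic carbon and a far better donor than any arene present, adds to the exocyclic methylene and restores aromaticity, while chroman C3 is a spectator.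

Compound list
1 | 2,4,6-trihydroxyacetophenone | CC(=O)c1c(O)cc(O)cc1O | starting material
2 | 3-chloro-3-methylbut-1-yne | CC(C)(Cl)C#C | starting material
3 | 1-[2,6-dihydroxy-4-(2-methylbut-3-yn-2-yloxy)phenyl]ethanone | CC(=O)c1c(O)cc(OC(C)(C)C#C)cc1O | intermediate
4 | 2-acetyl-5-(2-methylbut-3-yn-2-yloxy)benzene-1,3-diyl diacetate | CC(=O)c1c(OC(C)=O)cc(OC(C)(C)C#C)cc1OC(C)=O | intermediate
5 | 2-acetyl-5-hydroxy-4-(3-methylbuta-1,2-dien-1-yl)benzene-1,3-diyl diacetate (allenylphenol) | CC(=O)c1c(OC(C)=O)cc(O)c(C=C=C(C)C)c1OC(C)=O | intermediate
6 | 4-acetyl-3,5-diacetoxy-6-[(Z)-3-methylbut-2-enylidene]cyclohexa-2,4-dien-1-one (vinyl quinone methide) | CC(=O)C1=C(OC(C)=O)/C(=C/C=C(C)C)C(=O)C=C1OC(C)=O | intermediate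
7 | 6-acetyl-2,2-dimethyl-2H-chromene-5,7-diyl diacetate | CC(=O)c1c(OC(C)=O)cc2OC(C)(C)C=Cc2c1OC(C)=O | intermediate
8 | (3R,4R)-6-acetyl-3,4-epoxy-2,2-dimethylchroman-5,7-diyl diacetate | CC(=O)c1c(OC(C)=O)cc2OC(C)(C)[C@@H]3O[C@@H]3c2c1OC(C)=O | intermediate
9 | (3R)-6-acetyl-3-hydroxy-2,2-dimethylchroman-5,7-diyl diacetate | CC(=O)c1c(OC(C)=O)cc2OC(C)(C)[C@H](O)Cc2c1OC(C)=O | intermediate
10 | 1-[(3R)-3,5,7-trihydroxy-2,2-dimethylchroman-6-yl]ethanone | CC(=O)c1c(O)cc2OC(C)(C)[C@H](O)Cc2c1O | intermediate
11 | 1-{(3R)-8-[(dimethylamino)methyl]-3,5,7-trihydroxy-2,2-dimethylchroman-6-yl}ethanone hydroiodide | CC(=O)c1c(O)c(CN(C)C)c2OC(C)(C)[C@H](O)Cc2c1O.I | intermediate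
12 | methyl 3-oxopentanoate | CCC(=O)CC(=O)OC | starting material
13 | N-methoxy-N-methylpropanamide | CCC(=O)N(C)OC | starting material
14 | sodium lithium dienolate (dianion) of methyl 3-oxopentanoate | CC=C([O-])C=C([O-])OC.[Na+].[Li+] | intermediate
15 | methyl 4-methyl-3,5-dioxoheptanoate | CCC(=O)C(C)C(=O)CC(=O)OC | intermediate
16 | 6-ethyl-4-hydroxy-5-methyl-2H-pyran-2-one | CCc1oc(=O)cc(O)c1C | intermediate
17 | (3R)-6-acetyl-3,5-dihydroxy-2,2-dimethyl-8-methylidene-3,4-dihydro-2H-chromen-7(8H)-one (ortho-quinone methide) | CC(=O)C1=C(O)C2=C(OC(C)(C)[C@H](O)C2)C(=C)C1=O | intermediate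
18 | 3-{[(3R)-6-acetyl-3,5,7-trihydroxy-2,2-dimethylchroman-8-yl]methyl}-6-ethyl-4-hydroxy-5-methyl-2H-pyran-2-one | CCc1oc(=O)c(Cc2c(O)c(C(C)=O)c(O)c3c2OC(C)(C)[C@H](O)C3)c(O)c1C | target

Total step count: 10. Longest linear sequence: 8 (steps 1–7 and 10); steps 8 and 9 form the convergent branch.

Steps most likely to fail

**Step 4.**
- Enantioface discrimination may be incomplete, because the peri acetate at C5 crowds the path along which the alkene reaches the oxo group.
- The oxirane may also open early at C4 under the influence of the acid by-product or the neighbouring ester carbonyl. Such opening leaves C3 untouched, and a benzylic C4–O ester is still removed under the conditions of step 5, so stereochemical purity is the real concern.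
- The fallback secures purity by separating diastereomers instead of relying on the catalyst alone. It sets out from 9 and returns at 10.
- Alcohol 9 of insufficient enantiomeric purity is esterified with (1S)-(−)-camphanic chloride (pyridine, DMAP, CH2Cl2) to (3R)-6-acetyl-5,7-diacetoxy-2,2-dimethylchroman-3-yl (1S,4R)-camphanate F1.
- F1 is freed from its 3S diastereomer by crystallisation or chromatography. Prolonged methanolysis with K2CO3 in MeOH then removes all three esters and gives 10.

**Step 10.**
- The methylene unit may be exchanged between the partners by retro-Michael and retro-Mannich processes in the warm buffered medium. This would divert material into symmetrical dimers.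
- The fallback exchanges the roles of the two halves and omits step 7. It sets out from 16 and 10 and returns at 18.
- Pyranone 16 is aminomethylated with bis(dimethylamino)methane (CH2Cl2, 0 °C) to 3-[(dimethylamino)methyl]-6-ethyl-4-hydroxy-5-methyl-2H-pyran-2-one F2.
- F2 should lose dimethylamine near room temperature to give 6-ethyl-5-methyl-3-methylidenepyran-2,4-dione F3.
- Slow addition of F2 to an excess of triol 10 in AcOH/NaOAc-buffered MeCN lets C8 of 10 add to F3 in a Friedel–Crafts-type conjugate addition. This temperature is below the one at which the bridged product begins to exchange, and the addition gives 18.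

**Step 1.**
- The ambident phloroglucinol-type anion may be over-alkylated or C-alkylated, or the hindered tertiary chloride may convert sluggishly.
- The fallback builds the pyran ring by carbonyl condensation instead of etherification and rearrangement. It sets out from 1 and returns at 7.
- Compound 1 is heated with 3-methylbut-2-enal and catalytic ethylenediammonium diacetate in toluene (Knoevenagel-type C-alkylation, dehydration, oxa-6π closure) to give 1-(5,7-dihydroxy-2,2-dimethyl-2H-chromen-6-yl)ethanone F4.
- Closure through an ortho oxygen competes here, so a chromatographic separation of regioisomers on cheap material is needed.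
- Acetylation under the conditions of step 2 then gives 7.

Further compounds
F1 | step 4 | (3R)-6-acetyl-5,7-diacetoxy-2,2-dimethylchroman-3-yl (1S,4R)-camphanate | CC(=O)c1c(OC(C)=O)cc2OC(C)(C)[C@H](OC(=O)[C@@]34CC[C@@](C)(C(=O)O3)C4(C)C)Cc2c1OC(C)=O
F2 | step 10 | 3-[(dimethylamino)methyl]-6-ethyl-4-hydroxy-5-methyl-2H-pyran-2-one | CCc1oc(=O)c(CN(C)C)c(O)c1C
F3 | step 10 | 6-ethyl-5-methyl-3-methylidenepyran-2,4-dione | CCC1=C(C)C(=O)C(=C)C(=O)O1
F4 | step 1 | 1-(5,7-dihydroxy-2,2-dimethyl-2H-chromen-6-yl)ethanone | CC(=O)c1c(O)cc2OC(C)(C)C=Cc2c1O
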